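**Retrosynthetic overview**
- Target read from the SMILES: (3S)-5-hydroxy-7-methoxyphthalide carrying a (13S)-13-hydroxy-10-oxotetradecyl chain at C3. The last two steps only remove an O-benzyl group (phenol) and an O-TBS group (carbinol).
- Key disconnection: the C3–C3a bond and the lactone C–O bond together, by an enantioselective imidate-directed ortho C–H addition of an aryl N–H imidate to an aliphatic keto aldehyde with ring closure onto the imidate (new chemistry; sets C3).
- Arene partner: ethyl 4-(benzyloxy)-2-methoxybenzimidate, from 4-hydroxy-2-methoxybenzonitrile by benzylation, hydration and O-ethylation.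
- Chain partner: the carbinol centre is bought as (S)-γ-valerolactone; Weinreb amide plus undec-10-enyl Grignard reagent gives the ketone, and ozonolysis unmasks the aldehyde.
- Ring order: the benzene ring is bought; the lactone ring is the only ring formed, in the key step.

The enantiomer of the chiral cyclopentadienyl ligand that gives the (3S) lactone is used in step 8; the first run shows which one that is.

Catalyst of step 8: [CpxRhI2]2, where Cpx is an η5-cyclopentadienyl ligand whose two adjacent ring carbons are tied through CH2 groups to C2 and C2' of 3,3'-dimethoxy-1,1'-binaphthyl.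

**Route**

Step 1
Reactants: 1 4-hydroxy-2-methoxybenzonitrile
Product: 2 4-(benzyloxy)-2-methoxybenzonitrile
Conditions: BnBr, K2CO3, DMF, 60 °C
Reagents that add atoms: benzyl bromide, BrCc1ccccc1
Why: Williamson ether synthesis; the acidic phenol para to the nitrile is alkylated cleanly and no stereocentre is involved.

Step 2
Reactants: 2 4-(benzyloxy)-2-methoxybenzonitrile
Product: 3 4-(benzyloxy)-2-methoxybenzamide
Conditions: [PtH{(PMe2O)2H}(PMe2OH)] (1 mol %), EtOH/H2O 4:1, 80 °C
Reagents that add atoms: water, O
Why: Platinum-catalysed neutral nitrile hydration stops at the primary amide and tolerates the ortho methoxy group and the benzyl ether.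

Step 3
Reactants: 3 4-(benzyloxy)-2-methoxybenzamide
Product: 5 ethyl 4-(benzyloxy)-2-methoxybenzimidate, via imidatium tetrafluoroborate 4 (not isolated)
Conditions: Et3OBF4, CH2Cl2, rt; then cold sat. aq. NaHCO3
Reagents that add atoms: triethyloxonium tetrafluoroborate, CC[O+](CC)CC.F[B-](F)(F)F
Why: O-alkylation of a primary amide by a trialkyloxonium salt (Meerwein alkylation) gives the imidatium salt, which cold bicarbonate frees to the N–H imidate used as directing group.

Step 4
Reactants: 6 (S)-γ-valerolactone
Product: 7 (S)-4-hydroxy-N-methoxy-N-methylpentanamide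
Conditions: MeNH(OMe)·HCl, AlMe3, CH2Cl2, 0 °C to rt; then 0.5 M aq. HCl, 0 °C
Reagents that add atoms: N,O-dimethylhydroxylamine hydrochloride, CNOC.Cl
Why: Weinreb aminolysis of a lactone by the aluminium amide opens the ring at the acyl carbon, so the (S)-carbinol centre is untouched.

Step 5
Reactants: 7 (S)-4-hydroxy-N-methoxy-N-methylpentanamide
Product: 8 (S)-4-[(tert-butyldimethylsilyl)oxy]-N-methoxy-N-methylpentanamide
Conditions: TBSCl, imidazole, DMF, rt
Reagents that add atoms: tert-butyldimethylsilyl chloride, CC(C)(C)[Si](C)(C)Cl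
Why: Standard silyl ether formation caps the alcohol before it can relactonise and does not touch the stereocentre.

Step 6
Reactants: 8 (S)-4-[(tert-butyldimethylsilyl)oxy]-N-methoxy-N-methylpentanamide; 9 undec-10-en-1-yl bromide (11-bromoundec-1-ene)
Product: 12 (S)-2-[(tert-butyldimethylsilyl)oxy]hexadec-15-en-5-one, via undec-10-en-1-ylmagnesium bromide 10 (not isolated), via bromomagnesium hemiaminal chelate 11 (not isolated)
Conditions: 9, Mg, THF, 40 °C; then 8, THF, 0 °C; then 0.5 M aq. HCl, 0 °C
Reagents that add atoms: none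
Why: Weinreb ketone synthesis; the Grignard reagent adds only once because chelate 11 survives until the quench, and the silyl ether and stereocentre are inert.

Step 7
Reactants: 12 (S)-2-[(tert-butyldimethylsilyl)oxy]hexadec-15-en-5-one
Product: 14 (S)-14-[(tert-butyldimethylsilyl)oxy]-11-oxopentadecanal, via secondary ozonide 13 (not isolated)
Conditions: O3, CH2Cl2, −78 °C; then PPh3, −78 °C to rt
Reagents that add atoms: ozone, [O-][O+]=O
Why: Ozonolysis with reductive work-up cleaves only the terminal alkene to the aldehyde; ketone and silyl ether are inert to ozone.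

Step 8
Reactants: 5 ethyl 4-(benzyloxy)-2-methoxybenzimidate (1.5 equiv); 14 (S)-14-[(tert-butyldimethylsilyl)oxy]-11-oxopentadecanal
Product: 16 (S)-5-(benzyloxy)-3-[(S)-13-((tert-butyldimethylsilyl)oxy)-10-oxotetradecyl]-7-methoxyisobenzofuran-1(3H)-one, via cyclic N–H iminolactone 15 (not isolated)
Conditions: the appropriate enantiomer of [CpxRhI2]2 (2.5 mol %), AgSbF6 (10 mol %), 1-AdCO2H (20 mol %), 4 Å MS, DCE, 60 °C; then THF/H2O, AcOH (cat.), rt
Reagents that add atoms: water, O
Why: Proposed new method: an enantioselective chiral-cyclopentadienyl trivalent-rhodium-catalysed imidate-directed ortho C–H addition to an unactivated aliphatic aldehyde with lactonising capture, in which the N–H imidate binds the cationic CpxRh centre, carboxylate-assisted concerted metalation–deprotonation occurs at the only free ortho C–H (C6), the aldehyde (far more electrophilic than the remote dialkyl ketone) coordinates at the single open site with its chain turned away from the Cp face and the binaphthyl back wall so that insertion into the Rh–aryl bond takes one carbonyl face and, with the chosen ligand enantiomer, sets C3 as (S), and the reversible insertion is made irreversible when the rhodium alkoxide attacks the metal-activated imidate carbon and expels EtOH to give 15, which water hydrolyses to the lactone; the closest known reaction types are the racemic [Cp*RhCl2]2/AgSbF6 cascade of benzimidates and aldehydes to phthalides and chiral-Cp rhodium-catalysed enantioselective C–H additions to alkenes and tethered carbonyl groups.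

Step 9
Reactants: 16 (S)-5-(benzyloxy)-3-[(S)-13-((tert-butyldimethylsilyl)oxy)-10-oxotetradecyl]-7-methoxyisobenzofuran-1(3H)-one
Product: 17 (S)-3-[(S)-13-((tert-butyldimethylsilyl)oxy)-10-oxotetradecyl]-5-hydroxy-7-methoxyisobenzofuran-1(3H)-one
Conditions: H2 (1 atm), 10% Pd/C, EtOAc, rt
Reagents that add atoms: none
Why: Hydrogenolysis of the aryl benzyl ether; the lactone benzylic C–O bond lies in the arene plane and overlaps poorly with the π system, and the dialkyl ketone is not reduced at 1 atm, so only the benzyl group is lost.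

Step 10
Reactants: 17 (S)-3-[(S)-13-((tert-butyldimethylsilyl)oxy)-10-oxotetradecyl]-5-hydroxy-7-methoxyisobenzofuran-1(3H)-one
Product: 18 (S)-5-hydroxy-3-[(S)-13-hydroxy-10-oxotetradecyl]-7-methoxyisobenzofuran-1(3H)-one
Conditions: HF·pyridine, pyridine/THF, 0 °C to rt
Reagents that add atoms: none
Why: Buffered fluoride desilylation removes the secondary TBS ether without opening the lactone, cleaving the aryl methyl ether, or dehydrating the γ-hydroxy ketone; neither stereocentre is touched.

**Compound list**
1 | 4-hydroxy-2-methoxybenzonitrile | COc1cc(O)ccc1C#N | starting material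
2 | 4-(benzyloxy)-2-methoxybenzonitrile | COc1cc(OCc2ccccc2)ccc1C#N | intermediate
3 | 4-(benzyloxy)-2-methoxybenzamide | COc1cc(OCc2ccccc2)ccc1C(N)=O | intermediate
4 | ethyl 4-(benzyloxy)-2-methoxybenzimidatium tetrafluoroborate (not isolated) | CCOC(=[NH2+])c1ccc(OCc2ccccc2)cc1OC.F[B-](F)(F)F | intermediate
5 | ethyl 4-(benzyloxy)-2-methoxybenzimidate (N–H imidate) | CCOC(=N)c1ccc(OCc2ccccc2)cc1OC | intermediate
6 | (S)-γ-valerolactone [(S)-5-methyldihydrofuran-2(3H)-one] | C[C@H]1CCC(=O)O1 | starting material
7 | (S)-4-hydroxy-N-methoxy-N-methylpentanamide | CON(C)C(=O)CC[C@H](C)O | intermediate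
8 | (S)-4-[(tert-butyldimethylsilyl)oxy]-N-methoxy-N-methylpentanamide | CON(C)C(=O)CC[C@H](C)O[Si](C)(C)C(C)(C)C | intermediate
9 | undec-10-en-1-yl bromide (11-bromoundec-1-ene) | C=CCCCCCCCCCBr | starting material
10 | undec-10-en-1-ylmagnesium bromide (not isolated) | C=CCCCCCCCCC[Mg]Br | intermediate
11 | bromomagnesium (2S)-2-[(tert-butyldimethylsilyl)oxy]-5-[methoxy(methyl)amino]hexadec-15-en-5-olate, C5 unassigned (not isolated) | C=CCCCCCCCCCC(O[Mg]Br)(CC[C@H](C)O[Si](C)(C)C(C)(C)C)N(C)OC | intermediate
12 | (S)-2-[(tert-butyldimethylsilyl)oxy]hexadec-15-en-5-one | C=CCCCCCCCCCC(=O)CC[C@H](C)O[Si](C)(C)C(C)(C)C | intermediate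
13 | 3-[(S)-13-((tert-butyldimethylsilyl)oxy)-10-oxotetradecyl]-1,2,4-trioxolane, ring carbon unassigned (not isolated) | C1OC(CCCCCCCCCC(=O)CC[C@H](C)O[Si](C)(C)C(C)(C)C)OO1 | intermediate
14 | (S)-14-[(tert-butyldimethylsilyl)oxy]-11-oxopentadecanal | O=CCCCCCCCCCC(=O)CC[C@H](C)O[Si](C)(C)C(C)(C)C | intermediate
15 | (S)-5-(benzyloxy)-3-[(S)-13-((tert-butyldimethylsilyl)oxy)-10-oxotetradecyl]-7-methoxyisobenzofuran-1(3H)-imine (not isolated) | COc1cc(OCc3ccccc3)cc2c1C(=N)O[C@H]2CCCCCCCCCC(=O)CC[C@H](C)O[Si](C)(C)C(C)(C)C | intermediate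
16 | (S)-5-(benzyloxy)-3-[(S)-13-((tert-butyldimethylsilyl)oxy)-10-oxotetradecyl]-7-methoxyisobenzofuran-1(3H)-one | COc1cc(OCc3ccccc3)cc2c1C(=O)O[C@H]2CCCCCCCCCC(=O)CC[C@H](C)O[Si](C)(C)C(C)(C)C | intermediate
17 | (S)-3-[(S)-13-((tert-butyldimethylsilyl)oxy)-10-oxotetradecyl]-5-hydroxy-7-methoxyisobenzofuran-1(3H)-one | COc1cc(O)cc2c1C(=O)O[C@H]2CCCCCCCCCC(=O)CC[C@H](C)O[Si](C)(C)C(C)(C)C | intermediate
18 | (S)-5-hydroxy-3-[(S)-13-hydroxy-10-oxotetradecyl]-7-methoxyisobenzofuran-1(3H)-one | COc1cc(O)cc2c1C(=O)O[C@H]2CCCCCCCCCC(=O)CC[C@H](C)O | target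

**Totals**
Total step count: 10 (arene fragment steps 1–3, chain fragment steps 4–7, union and end game steps 8–10).
Longest linear sequence: 7 steps (6 → 7 → 8 → 12 → 14 → 16 → 17 → 18; steps 4–10).

**Three steps most likely to fail**

Step 8 (the proposed new step). Risks are low enantioselectivity with a flexible α-unbranched aldehyde, slow C–H metalation next to the ortho methoxy group at 60 °C, and aldol self-condensation of 14. The fallback uses known chemistry only, sets out from 5 and 14 and comes back at 16; the stereocentre is then set by asymmetric ketone reduction instead of by the C–C bond formation. The known achiral cascade ([Cp*RhCl2]2, AgSbF6, DCE, 110 °C, aqueous work-up) gives, through the C3-epimeric iminolactone F1, the phthalide as a 1:1 mixture at C3, the epimeric phthalide F2. KOH in MeOH/H2O opens the lactone to the potassium hydroxy carboxylate F3. Without acidification this is methylated (MeI, DMF) to the hydroxy ester F4 and oxidised at once (Dess–Martin periodinane, NaHCO3, CH2Cl2) to the aryl ketone F5, which erases the C3 centre. Noyori asymmetric transfer hydrogenation (RuCl[(S,S)-TsDPEN](p-cymene), HCO2H/Et3N, 30 °C) reduces the aryl ketone much faster than the dialkyl ketone and gives the (S)-benzylic alcohol F6, by analogy with acetophenone. F6 closes onto the neighbouring ester with loss of methanol (PPTS if needed) and rejoins the route at 16.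

Step 3. The free N–H imidate of an electron-rich, ortho-substituted arene can hydrolyse to ester or amide during the aqueous bicarbonate liberation. The fallback sets out from nitrile 2 and comes back at 5, bypassing 3 and 4. A Pinner reaction (dry HCl, EtOH/Et2O, 0–5 °C) gives the imidate hydrochloride F7, which is freed without water (Et3N, dry Et2O, filtration of the ammonium salt) and used directly as 5.

Step 9. Risks are slow or over-reductive hydrogenolysis (lactone C–O cleavage, ketone reduction). The fallback sets out from 16 and comes back at 17 without any new compound. It is a non-reductive Lewis acid debenzylation with cation transfer: BCl3 (2 equiv), pentamethylbenzene (3 equiv), CH2Cl2, −78 °C, 20 min, quenched with Et3N/MeOH at −78 °C. At this temperature the 7-methoxy group next to the carbonyl is not cleaved, and any partial loss of the silyl group is harmless because step 10 removes it anyway.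

**Further compounds**
F1 | step 8 | (3RS)-5-(benzyloxy)-3-[(S)-13-((tert-butyldimethylsilyl)oxy)-10-oxotetradecyl]-7-methoxyisobenzofuran-1(3H)-imine | COc1cc(OCc3ccccc3)cc2c1C(=N)OC2CCCCCCCCCC(=O)CC[C@H](C)O[Si](C)(C)C(C)(C)C
F2 | step 8 | (3RS)-5-(benzyloxy)-3-[(S)-13-((tert-butyldimethylsilyl)oxy)-10-oxotetradecyl]-7-methoxyisobenzofuran-1(3H)-one | COc1cc(OCc3ccccc3)cc2c1C(=O)OC2CCCCCCCCCC(=O)CC[C@H](C)O[Si](C)(C)C(C)(C)C
F3 | step 8 | potassium 4-(benzyloxy)-2-[(1RS,14S)-14-((tert-butyldimethylsilyl)oxy)-1-hydroxy-11-oxopentadecyl]-6-methoxybenzoate | [K+].[O-]C(=O)c1c(OC)cc(OCc2ccccc2)cc1C(O)CCCCCCCCCC(=O)CC[C@H](C)O[Si](C)(C)C(C)(C)C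
F4 | step 8 | methyl 4-(benzyloxy)-2-[(1RS,14S)-14-((tert-butyldimethylsilyl)oxy)-1-hydroxy-11-oxopentadecyl]-6-methoxybenzoate | COC(=O)c1c(OC)cc(OCc2ccccc2)cc1C(O)CCCCCCCCCC(=O)CC[C@H](C)O[Si](C)(C)C(C)(C)C
F5 | step 8 | methyl 4-(benzyloxy)-2-methoxy-6-[(S)-14-((tert-butyldimethylsilyl)oxy)-11-oxopentadecanoyl]benzoate | COC(=O)c1c(OC)cc(OCc2ccccc2)cc1C(=O)CCCCCCCCCC(=O)CC[C@H](C)O[Si](C)(C)C(C)(C)C
F6 | step 8 | methyl 4-(benzyloxy)-2-[(1S,14S)-14-((tert-butyldimethylsilyl)oxy)-1-hydroxy-11-oxopentadecyl]-6-methoxybenzoate | COC(=O)c1c(OC)cc(OCc2ccccc2)cc1[C@@H](O)CCCCCCCCCC(=O)CC[C@H](C)O[Si](C)(C)C(C)(C)C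
F7 | step 3 | ethyl 4-(benzyloxy)-2-methoxybenzimidate hydrochloride | CCOC(=[NH2+])c1ccc(OCc2ccccc2)cc1OC.[Cl-]
F0 | step 9 | none | none
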